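Its constants belong to no real substance; the rest is arithmetic.

The leftover came first: one L goes with one Z, so the charges of this flask leave 0.0500 M of Q over, and by charge J is the limiting reagent. But that is a statement about the end of the reaction, and the question is about a fixed time.

J 0.10 M; Q 0.150 M; time 3.0 min
- Z.L at 3.0 min, in percent of the J charged
- concentration of Z in solution at 3.0 min, in percent of saturation
- percentages count the J that a species holds: one J2 counts as two
- where a step has two of a species, its rate is k times that concentration squared, and two are used at each turn
- solid, in amounts per volume of the solution: J, Q
- at the start none of J is in solution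
- at the start none of Q is in solution
- Z means what is dissolved; the solid is not counted in it
- run time (flask): 3.0 min
    Z.L ⇌ E (K1 = 1.9, k1 = 0.0035 s⁻¹)
    J ⇌ Z, rate k2*(cs2 - [Z]) while solid is left; crystals form when [Z] > cs2 (cs2 = 0.057 M, k2 = 0.20 s⁻¹)
    2 J → J2 (k3 = 0.23 M⁻¹ s⁻¹)
    Q ⇌ L, rate k4*(cs4 - [L]) while solid is left; crystals form when [L] > cs4 (cs4 = 11 mM, k4 = 0.030 s⁻¹)
    Z + L → Z.L (k5 = 21 M⁻¹ s⁻¹)

So I reckoned by hand, treating the dissolving of Q as a feed into a tank. An L lasts about 0.835 s against [Z] at its solubility, far shorter than the 33.3 s time constant of the dissolving, so I expected [L] to stay small and what dissolves to be used.

My first way held [L] at nothing. The delivery ceiling, which is dissolution coefficient times solubility times time, divided by the J charged, came to 59.4%.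

My second way started from the consuming end. With [Z] at its solubility, feed and use balance at [L] = 2.69 × 10⁻⁴ M, and that reaction rate over the run gives 57.9%. The two ways part by 1.5 percentage points, and the first is the one that cheats, since [L] is not nothing. Going round once more, a lower [Z] raises [L] and cuts the feed further, so I committed to a little below the second figure for Z.L and E together. Their relaxation half-life of 2.16 min is shorter than the run, so I expected part of the Z.L to have moved on to E, and my hand stopped at that sum.

The forecast went further and gave 43% for Z.L and 38% of saturation for Z, with Z + L “limited by Q dissolving”.

The simulation gave 43.4% for Z.L and 37.5% of saturation for Z, so the forecast held within its margin. At 3.00 min Z.L was still being made 2.37 times faster than it was used up. Z.L and E together held 56.7%, a little below the ceiling of 59.4%.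

In the neighbour flask with 0.40 M of J, the same feed is spread over a larger charge, so the ceiling falls to 14.8%. That neighbour flask gave 11.0% of Z.L, and with E 14.3% together, just below the ceiling.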